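## The problem

The target, 5,7,3',6'-tetrahydroxy-6,8,2'-trimethoxyflavone (18), is a 2-aryl-4H-chromen-4-one whose ring A carries no hydrogen. C5 to C8 bear OH, OMe, OH and OMe in that order, and C4a and C8a are the fusion atoms to the pyranone ring C. Ring B is a methoxyhydroquinone joined to C2 through its most crowded carbon, C1', which lies between the 2'-methoxy and the 6'-hydroxy group. There is no stereocentre, and the C2–C1' axis should rotate freely because ring C offers only O1 and C3–H as neighbours. The stereocentres that appear on the way are racemic and are erased again, so none of them has to control anything. The selectivity problem is positional: four neighbouring oxygens on ring A must be told apart, two as methyl ethers (O6, O8) and two as free phenols (O5, O7). Only O5 is marked by the molecule itself, through its hydrogen bond to the C4 carbonyl. The phenols are fragile: the ring-B hydroquinone and any 5,8-dihydroxy intermediate oxidise easily to quinones, ring B competes for electrophilic reagents, and the acetal protecting groups that allow ortho-metalation are acid-labile. The feature that opens a short route is the run C5–C8: four contiguous oxygenated carbons with O5 and O8 para to each other, beside the C4a–C8a double bond of a 4-pyranone. This is the pattern a squarate ester delivers onto an alkene after addition of the alkenyl carbanion and thermal rearrangement.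

## Retrosynthesis

**18 from 17.** The last cut removes the two MOM acetals on ring B and the tert-butyl ether on O7. All three are acid-labile, so one operation ends the synthesis and the oxidation-prone hydroquinone is never carried through a further step. Benzyl ethers would have needed a separate hydrogenolysis. The forward step must cleave an acetal and a tertiary ether and leave three aryl methyl ethers alone.

**17 from 16.** The O8–CH3 bond is cut. O8 is born as a free hydroxyl in the ring-forming step, so it can only be methylated afterwards. Of the two hydroxyls of 16, the one on C5 is locked to the C4 carbonyl, so a single equivalent of methylating agent should find O8.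

**16 from 13 (key disconnection).** The C8–C8a bond is cut and C5 is joined to C8, which folds ring A back into a 4-hydroxycyclobutenone carrying a 4-pyranon-3-yl group. The neighbouring cuts close ring C onto a finished penta-oxygenated benzene or substitute ring A stepwise, and both need a hexasubstituted arene made by arene substitution. Here the six carbons of ring A shrink to a four-carbon squarate unit, which brings C5–C8 with their oxygens in fixed order, and to two carbons that already belong to the pyranone. The forward reaction needs outward rotation of the hydroxyl during ring opening, closure onto the single pyranone CH, and exclusion of oxygen.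

**13 from 9 and 11.** The bond between pyranone C5 (future C4a) and the carbinol carbon (future C5) is cut, giving a pyranonyl carbanion derived from iodide 9 and the mixed squarate 11. 1,2-Addition of an organometallic to a squarate ester is the standard entry to such cyclobutenones. O7 is differentiated at this stage by the tert-butyl group of 11, which also biases the addition and leaves in the final acid step. The carbanion must survive next to the pyranone carbonyl, and it must attack the carbonyl flanked by the methoxy-bearing carbon.

**11 from 10.** One methoxy group of commercial dimethyl squarate 10 is exchanged for tert-butoxy, a single O–C exchange at a vinylogous ester.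

**9 from 8.** The ring O–CH bond of the pyranone (future O1–C8a) and the C–I bond are cut together, which leads to the open-chain diketo enaminone 8. Halogenating a finished 2-aryl-4-pyranone would have to choose between C3 and C5 and would compete with electron-rich ring B. In 8 the only strongly nucleophilic carbon is the enaminone α-carbon, which becomes C5, so the halogen position is set by construction.

**8 from 4 and 5.** The bond between the aroyl carbon (future C2) and the methylene (future C3) is cut. This gives benzoic acid 4, activated as its chloride, and the commercial enaminone 5 as its enolate. Ring C is thus assembled from one four-carbon piece.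

**4 from 2 from 1.** The C1'–carboxyl bond is cut. C1' is the one ring position of 2 that lies between two oxygen substituents, so directed lithiation and carboxylation install the carbon. Bis-ether 2 comes from commercial methoxyhydroquinone 1 by protection.

## Roads not taken

**Alternative 1:** Ring C is cut at O1–C8a and C4–C4a. Ring A comes from aryne A4, released by CsF from the symmetric silyl bis-triflate A2. C2–C4 and ring B come from the arylpropiolic acid A3. The carboxylate oxygen of A3 adds to A4 at the carbon remote from the remaining triflate, the acyl group shifts to the neighbouring carbanionic carbon, and the freed phenoxide closes ring C by conjugate addition to the alkyne, giving A1.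
- Merits: this is the most convergent assembly. The symmetry of A2 removes any question of which triflate leaves, and the surviving triflate marks O5.
- Weak points: A2 is a hexasubstituted benzene with five oxygens and a silyl group, and it must be built by stepwise arene substitution. A4 is flanked on both sides, and the site of addition rests on the difference between a triflate and a methoxy neighbour. The end game needs three different deprotections (hindered aryl triflate, benzyl, MOM).
- Comparison: if A2 were at hand, this road would be shorter from there, and its ring closure has closer analogy than a benzannulation onto a pyranone. The chosen plan sets against this a commercial squarate that carries all four ring-A oxygens and a single acid step at the end.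

**Alternative 2:** Ring C is cut at C4–C4a and O1–C2. Heating the symmetric resorcinol A6, which has one ring hydrogen, with the aroylacetic ester A7 without solvent acylates that single carbon, and cyclodehydration closes ring C to A5.
- Merits: this is the shortest conceivable assembly. The reaction type is long established for phloroglucinol-like phenols, the symmetry of A6 removes regiochemistry, and the 5-hydroxyl emerges free.
- Weak points: A6 is a penta-oxygenated, air-sensitive benzene that is not an article of commerce, and it needs several oxidation-level changes on an arene. The temperature rules out acetal protection, hence the benzyl ethers. The ketone of A7 is shielded by two ortho substituents, which hampers cyclodehydration.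
- Comparison: in step count from the two fragments and in precedent for the ring-forming step this road is better. The chosen plan sets against it that no penta-oxygenated benzene has to be made or handled.

**Alternative 3:** Ring C is cut at O1–C8a. The diketone A9, whose ring A comes from syringic acid A10 by benzylation and double bromination, is closed with CuI, 1,10-phenanthroline and Cs2CO3 by O-arylation of its enol at one of two equivalent C–Br bonds, giving A8.
- Merits: A10 is cheap and already has the O6, O7, O8 pattern. The dibromination needs no regiocontrol, the copper-mediated closure is an established type, and MOM groups survive.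
- Weak points: O5 is missing. The bromine of A8 must be turned into a hydroxyl at the most hindered position of the arene, between C4a and the C6 methoxy group, with reduction of the C–Br bond as a competitor. A9 has two doubly ortho-substituted aryl ketones and is hard to assemble. The end game has three operations.
- Comparison: every step is of a known type and the ring-A source is the cheapest, so this road is less of a gamble than the thermal benzannulation. The chosen plan sets against it that all four oxygens arrive with the ring and that the route is shorter.

Key step: step 7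

Assumption: the C2–C1' bond rotates freely in all intermediates, so no atropisomers are counted. Diketone 8 is drawn in the diketo form although it should exist largely as an enol.

## Route

Step 1
Reactants: 1 methoxyhydroquinone (2-methoxybenzene-1,4-diol)
Product: 2 2-methoxy-1,4-bis(methoxymethoxy)benzene
Conditions: NaH (2.4 equiv), MOMCl (2.4 equiv), DMF, 0 °C to rt, argon
Reagents that add atoms: chloromethyl methyl ether, COCCl
Why: Double Williamson etherification of the bis-phenoxide; MOM ethers are chosen because they direct the lithiation of step 2, tolerate the organometallic steps and leave with acid in step 9.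

Step 2
Reactants: 2 2-methoxy-1,4-bis(methoxymethoxy)benzene
Product: 4 2-methoxy-3,6-bis(methoxymethoxy)benzoic acid, via aryllithium 3 (not isolated)
Conditions: n-BuLi (1.15 equiv), TMEDA, THF, −20 to 0 °C; CO2, −78 °C to rt; cold 1 M HCl to pH 3
Reagents that add atoms: carbon dioxide, O=C=O
Why: Directed ortho-metalation removes the one ring hydrogen that lies between two oxygen directing groups (OMe and OMOM), the site at which 1,2,4-trialkoxybenzenes are lithiated, and the aryllithium is carboxylated. Brief, cold acidification keeps the MOM acetals.

Step 3
Reactants: 4 2-methoxy-3,6-bis(methoxymethoxy)benzoic acid; 5 (E)-4-(dimethylamino)but-3-en-2-one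
Product: 8 (4E)-5-(dimethylamino)-1-[2-methoxy-3,6-bis(methoxymethoxy)phenyl]pent-4-ene-1,3-dione, via acid chloride 6 (not isolated), via lithium enolate 7 (not isolated)
Conditions: 4, 1-chloro-N,N,2-trimethylprop-1-en-1-amine (1.05 equiv), CH2Cl2, 0 °C to rt, evaporate; 5 (2.2 equiv), LiN(SiMe3)2 (2.2 equiv), THF, −78 °C; add 6, −78 to −30 °C; aq. NH4Cl
Reagents that add atoms: none
Why: The α-chloroenamine gives the acid chloride without liberating HCl, so the MOM groups survive. Claisen-type C-acylation of the lithium enolate of this vinylogous amide is the established entry to the 1,3-diketones that close to 2-substituted 4-pyranones; the second equivalent of enolate takes up the acidic diketone proton.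

Step 4
Reactants: 8 (4E)-5-(dimethylamino)-1-[2-methoxy-3,6-bis(methoxymethoxy)phenyl]pent-4-ene-1,3-dione
Product: 9 5-iodo-2-[2-methoxy-3,6-bis(methoxymethoxy)phenyl]-4H-pyran-4-one
Conditions: I2 (1.2 equiv), CHCl3, rt, dark; aq. Na2S2O3/NaHCO3
Reagents that add atoms: iodine, II
Why: Iodine attacks the nucleophilic α-carbon of the enaminone, the enol oxygen of the diketone adds to the iminium carbon and dimethylamine is lost; this is the iodine-induced cyclisation by which 2-hydroxyaryl enaminones give 3-iodochromones. The iodine enters at pyranone C5 by construction, and iodine without an activator leaves electron-rich ring B alone.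

Step 5
Reactants: 10 dimethyl squarate (3,4-dimethoxycyclobut-3-ene-1,2-dione)
Product: 11 3-tert-butoxy-4-methoxycyclobut-3-ene-1,2-dione
Conditions: t-BuOK (1.0 equiv), THF, −78 to −40 °C; aq. NH4Cl
Reagents that add atoms: potassium tert-butoxide, CC(C)(C)[O-].[K+]
Why: Addition–elimination of tert-butoxide at a vinylogous ester carbon (alkoxide exchange of a squarate ester). KOMe is the weaker base and poorly soluble in THF, and a second exchange would force two tert-butoxy groups side by side, so the mixed ester should predominate.

Step 6
Reactants: 9 5-iodo-2-[2-methoxy-3,6-bis(methoxymethoxy)phenyl]-4H-pyran-4-one; 11 3-tert-butoxy-4-methoxycyclobut-3-ene-1,2-dione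
Product: 13 racemic 2-tert-butoxy-4-hydroxy-3-methoxy-4-{6-[2-methoxy-3,6-bis(methoxymethoxy)phenyl]-4-oxo-4H-pyran-3-yl}cyclobut-2-en-1-one, via pyranonylmagnesium chloride 12 (not isolated)
Conditions: 9, iPrMgCl·LiCl (1.05 equiv), THF, −40 °C, 30 min; transfer into 11 (1.3 equiv), THF, −78 °C; aq. NH4Cl at −78 °C; chromatography on Et3N-deactivated silica (minor regioisomer removed)
Reagents that add atoms: none
Why: Iodine–magnesium exchange on an α-iodo-β-oxygenated enone gives an alkenylmagnesium species held by chelation to the carbonyl at low temperature, and it adds 1,2 to the squarate as Grignard reagents do. The carbonyl flanked by the methoxy carbon is less shielded and is deactivated only by the twisted, weakly donating tert-butoxy group, so attack there should prevail. The carbinol centre forms racemic and disappears in step 7.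

Step 7
Reactants: 13 racemic 2-tert-butoxy-4-hydroxy-3-methoxy-4-{6-[2-methoxy-3,6-bis(methoxymethoxy)phenyl]-4-oxo-4H-pyran-3-yl}cyclobut-2-en-1-one
Product: 16 7-tert-butoxy-5,8-dihydroxy-6-methoxy-2-[2-methoxy-3,6-bis(methoxymethoxy)phenyl]-4H-chromen-4-one, via dienylketene 14 (not isolated), via cyclohexadienone 15 (not isolated)
Conditions: degassed toluene (0.02 M), 110 °C, argon
Reagents that add atoms: none
Why: Heating opens the cyclobutenone by conrotatory 4π cleavage of the bond between the carbonyl carbon and the carbinol carbon; the hydroxyl, as a donor, rotates outward, so the pyranonyl group turns inward and dienylketene 14 has the (3Z) geometry in which the ketene faces the pyranone. Thermal disrotatory 6π electrocyclisation of the ketene C=C, the central C=C and the C2=C3 bond of the pyran-3-yl group then joins the ketene carbon to the pyranone CH, forming the C8–C8a bond and the six-membered ring A as cyclohexadienone 15. Enolisation of 15, driven by aromatisation, moves the C8a hydrogen to O8 and gives the 5,8-hydroquinone 16. The closest known reaction is the Moore rearrangement of 4-alkenyl- and 4-aryl-4-hydroxycyclobutenones made from squarate esters, which gives hydroquinones under these conditions; the 4-pyranon-3-yl group is a new member of this family of unsaturated partners. No stereocentre survives: the carbinol centre of 13 becomes sp2 in 14 and the C8a centre of 15 is lost on enolisation. The step needs outward torquoselectivity, which the hydroxyl secures, and a single site of closure, which is fixed because the attachment carbon has only one CH neighbour, the other being the C4 carbonyl carbon. The squarate carbons arrive as C5–C8 with their oxygens in the order set in step 6, so O6 is methylated, O7 is tert-butylated and O5 and O8 are free. Oxygen is excluded because 16 is an electron-rich hydroquinone.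

Step 8
Reactants: 16 7-tert-butoxy-5,8-dihydroxy-6-methoxy-2-[2-methoxy-3,6-bis(methoxymethoxy)phenyl]-4H-chromen-4-one
Product: 17 7-tert-butoxy-5-hydroxy-6,8-dimethoxy-2-[2-methoxy-3,6-bis(methoxymethoxy)phenyl]-4H-chromen-4-one
Conditions: MeI (1.1 equiv), K2CO3 (1.5 equiv), degassed acetone, rt, argon
Reagents that add atoms: iodomethane, CI
Why: Partial O-methylation as practised on 5,8-dihydroxyflavones: the 5-hydroxyl is tied to the C4 carbonyl by a hydrogen bond and is far less acidic and nucleophilic, so one equivalent of MeI should alkylate O8 only. Air is excluded because the hydroquinone anion autoxidises.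

Step 9
Reactants: 17 7-tert-butoxy-5-hydroxy-6,8-dimethoxy-2-[2-methoxy-3,6-bis(methoxymethoxy)phenyl]-4H-chromen-4-one
Product: 18 2-(3,6-dihydroxy-2-methoxyphenyl)-5,7-dihydroxy-6,8-dimethoxy-4H-chromen-4-one (5,7,3',6'-tetrahydroxy-6,8,2'-trimethoxyflavone)
Conditions: HCl (3 M in MeOH), degassed, 50 °C, argon
Reagents that add atoms: none
Why: Acidic methanolysis cleaves the two MOM acetals (methanol takes up the methoxymethyl cation) and the aryl tert-butyl ether (the tert-butyl cation leaves as isobutene), while aryl methyl ethers are inert. Ring A is symmetric towards acid-induced opening and reclosure of ring C (Wessely–Moser rearrangement), so that process would only regenerate 18.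

## Compound list

1 | methoxyhydroquinone (2-methoxybenzene-1,4-diol) | COc1cc(O)ccc1O | starting material
2 | 2-methoxy-1,4-bis(methoxymethoxy)benzene | COCOc1ccc(OCOC)c(OC)c1 | intermediate
3 | [2-methoxy-3,6-bis(methoxymethoxy)phenyl]lithium | [Li]c1c(OC)c(OCOC)ccc1OCOC | intermediate
4 | 2-methoxy-3,6-bis(methoxymethoxy)benzoic acid | COCOc1ccc(OCOC)c(OC)c1C(=O)O | intermediate
5 | (E)-4-(dimethylamino)but-3-en-2-one | CN(C)/C=C/C(C)=O | starting material
6 | 2-methoxy-3,6-bis(methoxymethoxy)benzoyl chloride | COCOc1ccc(OCOC)c(OC)c1C(=O)Cl | intermediate
7 | lithium (3E)-4-(dimethylamino)buta-1,3-dien-2-olate | [Li]OC(=C)/C=C/N(C)C | intermediate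
8 | (4E)-5-(dimethylamino)-1-[2-methoxy-3,6-bis(methoxymethoxy)phenyl]pent-4-ene-1,3-dione | COCOc1ccc(OCOC)c(OC)c1C(=O)CC(=O)/C=C/N(C)C | intermediate
9 | 5-iodo-2-[2-methoxy-3,6-bis(methoxymethoxy)phenyl]-4H-pyran-4-one | COCOc1ccc(OCOC)c(OC)c1-c1cc(=O)c(I)co1 | intermediate
10 | dimethyl squarate (3,4-dimethoxycyclobut-3-ene-1,2-dione) | COC1=C(OC)C(=O)C1=O | starting material
11 | 3-tert-butoxy-4-methoxycyclobut-3-ene-1,2-dione | COC1=C(OC(C)(C)C)C(=O)C1=O | intermediate
12 | chloro{6-[2-methoxy-3,6-bis(methoxymethoxy)phenyl]-4-oxo-4H-pyran-3-yl}magnesium (LiCl complex) | Cl[Mg]c1coc(-c2c(OC)c(OCOC)ccc2OCOC)cc1=O | intermediate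
13 | racemic 2-tert-butoxy-4-hydroxy-3-methoxy-4-{6-[2-methoxy-3,6-bis(methoxymethoxy)phenyl]-4-oxo-4H-pyran-3-yl}cyclobut-2-en-1-one | COC1=C(OC(C)(C)C)C(=O)C1(O)c1coc(-c2c(OC)c(OCOC)ccc2OCOC)cc1=O | intermediate
14 | (3Z)-2-tert-butoxy-4-hydroxy-3-methoxy-4-{6-[2-methoxy-3,6-bis(methoxymethoxy)phenyl]-4-oxo-4H-pyran-3-yl}buta-1,3-dien-1-one | O=C=C(OC(C)(C)C)/C(OC)=C(/O)c1coc(-c2c(OC)c(OCOC)ccc2OCOC)cc1=O | intermediate
15 | racemic 7-tert-butoxy-5-hydroxy-6-methoxy-2-[2-methoxy-3,6-bis(methoxymethoxy)phenyl]-8aH-chromene-4,8-dione | O=C1C(OC(C)(C)C)=C(OC)C(O)=C2C(=O)C=C(-c3c(OC)c(OCOC)ccc3OCOC)OC12 | intermediate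
16 | 7-tert-butoxy-5,8-dihydroxy-6-methoxy-2-[2-methoxy-3,6-bis(methoxymethoxy)phenyl]-4H-chromen-4-one | COCOc1ccc(OCOC)c(OC)c1-c1cc(=O)c2c(O)c(OC)c(OC(C)(C)C)c(O)c2o1 | intermediate
17 | 7-tert-butoxy-5-hydroxy-6,8-dimethoxy-2-[2-methoxy-3,6-bis(methoxymethoxy)phenyl]-4H-chromen-4-one | COCOc1ccc(OCOC)c(OC)c1-c1cc(=O)c2c(O)c(OC)c(OC(C)(C)C)c(OC)c2o1 | intermediate
18 | 2-(3,6-dihydroxy-2-methoxyphenyl)-5,7-dihydroxy-6,8-dimethoxy-4H-chromen-4-one | COc1c(O)ccc(O)c1-c1cc(=O)c2c(O)c(OC)c(O)c(OC)c2o1 | target

## Step count and risks

Total step count: 9.
Longest linear sequence: 8 steps (steps 1, 2, 3, 4, 6, 7, 8, 9 from 1); step 5 is a one-step side branch.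

Least certain steps:

**Step 7 (key step).** The most likely failure is a slow electrocyclisation. The pyranone CH is the electron-poor end of a vinylogous ester and part of a partly aromatic ring. A long-lived ketene can then be captured by the neighbouring hydroxyl to give a butenolide, or it can oligomerise. Autoxidation of the product is a second risk. Fallback, from 13 back to 16: the carbinol is silylated (Et3SiOTf, 2,6-lutidine, CH2Cl2, −78 °C) to the triethylsilyl ether F1. F1 can no longer add its oxygen to the ketene and allows thermolysis up to 140 °C in xylene. Rearrangement then gives the 5-silyloxy-8-hydroxyflavone F2, a mono-protected hydroquinone, and buffered fluoride (Bu4NF, AcOH) returns it to the route at 16. Thermal rearrangement of 4-silyloxycyclobutenones to mono-silylated hydroquinones is an established variant.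

**Step 6.** Two things may go wrong. Attack at the carbonyl flanked by the tert-butoxy carbon would erode site selectivity. The carbanion may also be lost, by ring opening through β-elimination of the ring oxygen or by conjugate attack of iPrMgCl on the pyranone. Fallback, from 9 back to 13: zinc dust with LiCl in THF inserts into the C–I bond to give the pyranonylzinc iodide F3, which is too weakly basic to open the ring and needs no sacrificial Grignard reagent. Its addition to 11 is then promoted by MgCl2, as in Lewis-acid-assisted additions of organozinc halides to ketones.

**Step 4.** Iodination may occur at the doubly activated methylene of the diketone, or acid formed in the flask may close the ring before iodine is taken up, giving an iodine-free or wrongly iodinated pyranone. Fallback, from 5 and 6 back to 9: enaminone 5 is iodinated at its α-carbon first (I2, Et3N, CH2Cl2) to the iodoenaminone F4. F4 is deprotonated with LiN(SiMe3)2 and acylated with 6 as in step 3 to the iodo diketone F5, and AcOH closes the ring to 9. The iodine position is then fixed before the diketone exists.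

**Step 5.** The alkoxide may attack a ring carbonyl and cleave the four-membered ring, or the exchange may stop at a mixture that is hard to separate from 10. Fallback, from 10 back to 11: one ester is hydrolysed (NaOH, 1 equiv, then acid) to the monomethyl squarate F6, Ag2O gives the silver salt F7, and O-alkylation with t-BuBr in ether gives 11. Alkylation of silver squarates is an established route to hindered squarate esters.

**Step 8.** Autoxidation of the hydroquinone anion to the 5,8-quinone may outrun alkylation. Fallback, from 16 back to 17: 16 is oxidised on purpose (Ag2O) to the flavone-5,8-quinone F8, which is air-stable and can be purified. Reduction with Na2S2O4 in a two-phase system, followed in the same flask by K2CO3 and MeI (reductive methylation), gives 17 without the free hydroquinone being handled.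

## Further compounds

F1 | step 7 | racemic 2-tert-butoxy-3-methoxy-4-{6-[2-methoxy-3,6-bis(methoxymethoxy)phenyl]-4-oxo-4H-pyran-3-yl}-4-[(triethylsilyl)oxy]cyclobut-2-en-1-one | COC1=C(OC(C)(C)C)C(=O)C1(O[Si](CC)(CC)CC)c1coc(-c2c(OC)c(OCOC)ccc2OCOC)cc1=O
F2 | step 7 | 7-tert-butoxy-8-hydroxy-6-methoxy-2-[2-methoxy-3,6-bis(methoxymethoxy)phenyl]-5-[(triethylsilyl)oxy]-4H-chromen-4-one | COCOc1ccc(OCOC)c(OC)c1-c1cc(=O)c2c(O[Si](CC)(CC)CC)c(OC)c(OC(C)(C)C)c(O)c2o1
F3 | step 6 | iodo{6-[2-methoxy-3,6-bis(methoxymethoxy)phenyl]-4-oxo-4H-pyran-3-yl}zinc | I[Zn]c1coc(-c2c(OC)c(OCOC)ccc2OCOC)cc1=O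
F4 | step 4 | (Z)-4-(dimethylamino)-3-iodobut-3-en-2-one | CN(C)/C=C(\I)C(C)=O
F5 | step 4 | (4Z)-5-(dimethylamino)-4-iodo-1-[2-methoxy-3,6-bis(methoxymethoxy)phenyl]pent-4-ene-1,3-dione | COCOc1ccc(OCOC)c(OC)c1C(=O)CC(=O)/C(I)=C/N(C)C
F6 | step 5 | 3-hydroxy-4-methoxycyclobut-3-ene-1,2-dione | COC1=C(O)C(=O)C1=O
F7 | step 5 | silver 2-methoxy-3,4-dioxocyclobut-1-en-1-olate | COC1=C([O-])C(=O)C1=O.[Ag+]
F8 | step 8 | 7-tert-butoxy-6-methoxy-2-[2-methoxy-3,6-bis(methoxymethoxy)phenyl]-4H-chromene-4,5,8-trione | COCOc1ccc(OCOC)c(OC)c1-c1cc(=O)c2c(o1)C(=O)C(OC(C)(C)C)=C(OC)C2=O
A1 | alternative 1 | 7-(benzyloxy)-6,8-dimethoxy-2-[2-methoxy-3,6-bis(methoxymethoxy)phenyl]-4-oxo-4H-chromen-5-yl trifluoromethanesulfonate | COCOc1ccc(OCOC)c(OC)c1-c1cc(=O)c2c(OS(=O)(=O)C(F)(F)F)c(OC)c(OCc3ccccc3)c(OC)c2o1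
A2 | alternative 1 | 5-(benzyloxy)-4,6-dimethoxy-2-(trimethylsilyl)-1,3-phenylene bis(trifluoromethanesulfonate) | COc1c(OCc2ccccc2)c(OC)c(OS(=O)(=O)C(F)(F)F)c([Si](C)(C)C)c1OS(=O)(=O)C(F)(F)F
A3 | alternative 1 | 3-[2-methoxy-3,6-bis(methoxymethoxy)phenyl]prop-2-ynoic acid | COCOc1ccc(OCOC)c(OC)c1C#CC(=O)O
A4 | alternative 1 | 5-(benzyloxy)-4,6-dimethoxy-1,2-didehydrobenzen-3-yl trifluoromethanesulfonate | COC1=C(OCc2ccccc2)C(OC)=C(OS(=O)(=O)C(F)(F)F)C#C1
A5 | alternative 2 | 7-(benzyloxy)-2-[3,6-bis(benzyloxy)-2-methoxyphenyl]-5-hydroxy-6,8-dimethoxy-4H-chromen-4-one | COc1c(OCc2ccccc2)ccc(OCc2ccccc2)c1-c1cc(=O)c2c(O)c(OC)c(OCc3ccccc3)c(OC)c2o1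
A6 | alternative 2 | 5-(benzyloxy)-4,6-dimethoxybenzene-1,3-diol | COc1c(O)cc(O)c(OC)c1OCc1ccccc1
A7 | alternative 2 | ethyl 3-[3,6-bis(benzyloxy)-2-methoxyphenyl]-3-oxopropanoate | CCOC(=O)CC(=O)c1c(OC)c(OCc2ccccc2)ccc1OCc1ccccc1
A8 | alternative 3 | 7-(benzyloxy)-5-bromo-6,8-dimethoxy-2-[2-methoxy-3,6-bis(methoxymethoxy)phenyl]-4H-chromen-4-one | COCOc1ccc(OCOC)c(OC)c1-c1cc(=O)c2c(Br)c(OC)c(OCc3ccccc3)c(OC)c2o1
A9 | alternative 3 | 1-[4-(benzyloxy)-2,6-dibromo-3,5-dimethoxyphenyl]-3-[2-methoxy-3,6-bis(methoxymethoxy)phenyl]propane-1,3-dione | COCOc1ccc(OCOC)c(OC)c1C(=O)CC(=O)c1c(Br)c(OC)c(OCc2ccccc2)c(OC)c1Br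
A10 | alternative 3 | syringic acid (4-hydroxy-3,5-dimethoxybenzoic acid) | COc1cc(C(=O)O)cc(OC)c1O
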